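Watch the links.

| flask | first end groups | second end groups | remark | time |
|---|---|---|---|---|
| eta | 0.093 M | 0.95 equiv | run made earlier |  |
| epsilon | 0.093 M | 1.4 equiv | run made earlier |  |
| violet | 0.093 M (fed, over 6.0 min) | 0.950 equiv | all else is in the flask from the start; the feed brings no volume worth counting | 10 min |
| green | 0.093 M (in portions, 5, over 6.0 min) | 0.950 equiv | first portion at the start, last at 6.0 min | 10 min |
| teal | 0.093 M | 0.950 equiv | everything together at the start | 10 min |
| red | 0.093 M | 0.950 equiv (fed, over 6.0 min) | all else is in the flask from the start; the feed brings no volume worth counting | 10 min |

eta run (percent of the first end groups charged)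

| time / min | links / % | over-reaction product / % |
|---|---|---|
| 0.833 | 26.5 | 0.9 |
| 2.00 | 25.4 | 5.7 |
| 4.00 | 21.9 | 10.1 |
| 10.0 | 14.1 | 19.7 |

epsilon run (percent of the first end groups charged)

| time / s | links / % | over-reaction product / % |
|---|---|---|
| 10.0 | 34.3 | 0.2 |
| 12.0 | 34.0 | 2.6 |
| 25.0 | 35.9 | 1.9 |
| 60.0 | 32.2 | 5.2 |

(each reading ± 1 percentage point)

- the flask with the highest share of links in links plus over-reaction product ("all alike" if they lie within 1.5 percentage points) (violet / green / teal / red / all alike)
- share of links in links plus over-reaction product at the end, violet
- share of links in links plus over-reaction product at the end, green
- share of links in links plus over-reaction product at the end, teal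
- share of links in links plus over-reaction product at the end, red

- amounts and yields of links count crystals too
- given per volume of solution although it is solid: crystals
- what was read earlier has a scatter of 1 percentage point, one standard deviation
- steps under discussion: first end groups + second end groups <-> links; crystals <-> links; second end groups + links -> over-reaction product

Climb the ladder of times. Seconds come first: the epsilon run holds 34.3 % links at 10.0 s and 32.2 % at 60.0 s, so take c(links) as following c(first end groups)·c(second end groups) from moment to moment. Next comes the feed, 6.0 min. Over-reaction is the top rung. In eta, over-reaction product rises from 5.7 % at 2.00 min to 19.7 % at 10.0 min, with 21.9 % links at 4.00 min as the standing level. Define the link lifetime τ, standing links divided by their rate of loss to over-reaction product, a pseudo-first-order lifetime: 12.5 min. That is longer than the 10 min of the flasks and about twice the feed, so the loss goes on through the whole time.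

Now compare rates at one moment. If the step runs as written, τ shrinks as c(second end groups) grows, so the loss c(links)/τ goes with c(first end groups) times c(second end groups) squared. Reckoned on charges, with half of the fed charge in and what links and over-reaction product hold left out, red loses at a quarter of teal's rate and violet at half. Green is violet in steps. Then follow the drift: once the feed stops the charges match, and what remains is the loss held off during the feed. Teal repeats eta, whose last reading gives 41.7 %. My order: red, then violet and green together, then teal.

The forecast gives violet 52 %, green 51 %, teal 42 %, red 57 %: “Red should be best.”

The flasks give violet 50.5 %, green 50.2 %, teal 43.4 %, red 56.5 %; red leads.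

    first end groups + second end groups ⇌ links (K = 6.10 /M, k = 11.0 /M/s)
    crystals ⇌ links, rate k2*(cs2 - [links]) while solid is left; crystals form when [links] > cs2 (solubility = 0.0540 M, k = 0.210 /s)
    second end groups + links → over-reaction product (k = 0.0330 /M/s)

In red at 3.13 min, dissolved links fall back 1800 times faster than they go on. There the forward making alone would halve second end groups in 0.81 s, the loss to over-reaction product in 25 min. From the end of its feed to 10.0 min, red shows τ of 10.2 min. The neighbour like red with 3.80 equiv of second end groups keeps 55.0 % of its own charge at 10.0 min, while teal, on eta's recipe, holds 53.2 % of its own at 5.00 min; scaling eta's τ by these amounts, charges counted, gives 3.03 min, and that neighbour ends with a share of 12.0 % and 80.0 % over-reaction product.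

Readings and results are calculated with made-up constants; scatter was added.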